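**Easy step.** In the zeta run, G and J together hold 100 % of the Q charged at the last reading, and the late readings of that run lie flat within scatter. So the flask should stop with its Q reacted, and G is what J leaves. The small share, J, is the one to reckon.

| flask | Q | D | remark | time |
|---|---|---|---|---|
| theta | 0.46 M | 1.22 M | run made earlier |  |
| zeta | 1 M | 1.22 M | run made earlier |  |
| eta | 0.68 M | 0.61 M | run made earlier |  |
| flask | 0.68 M | 1.22 M |  | 5.0 h |

- theta (time / h: G / %, J / %): 0.333: 84.3, 15.6; 1.00: 93.3, 5.6; 1.50: 93.1, 6.0; 2.50: 94.2, 7.1; 4.00: 94.5, 4.0; 5.00: 94.6, 4.9; 6.00: 94.7, 4.6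
- zeta (time / h: G / %, J / %): 0.500: 79.5, 21.0; 0.667: 80.1, 20.0; 1.00: 81.7, 18.7; 1.50: 80.5, 17.7; 2.50: 78.8, 19.6; 4.00: 80.4, 18.5; 6.00: 81.0, 19.0
- eta (time / h: G / %, J / %): 0.500: 63.8, 36.8; 0.833: 64.0, 34.5; 1.50: 63.5, 37.6; 3.00: 63.7, 35.8; 6.00: 64.2, 34.1

(readings scatter by 1 percentage point)

* the state of affairs at 5.0 h: stopped, and by what, or still going (it is still moving / forward and back rates have come level / all of Q has reacted)
* G at 5.0 h, in percent of the Q charged
* J at 5.0 h, in percent of the Q charged

- the numbers in the tables scatter by 1 percentage point (one standard deviation)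
- the reaction counts as stopped when no species that holds the Q changes by six tenths of a point or more over the second half of the time

**Two remainders.** The theta and zeta runs share the flask's D, while eta holds half of it, so theta and zeta are the two to compare. Over their last 3 readings, J stands at 4.50 % in theta and 19.0 % in zeta. Dividing that difference by the difference in Q gives the remainder slope, the share left as J per molar of Q at this D: 0.269 M⁻¹. For the flask, my reckoning gives J 10.4 % and G 89.6 %, from readings that scatter by 1 percentage point.

**The forecast.** It expects G 90 % and J 10 %, and for the state of the flask it chooses "forward and back rates have come level", on the ground that “J + D ⇌ G has reached balance”. On J it lies close to my reckoning, but on the stop the two differ.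

**The flask.** The state of the flask is "all of Q has reacted", with G 90.1 % and J 9.91 %.

    Q → J (k = 0.0280 s⁻¹)
    D → L (k = 0.00340 s⁻¹)
    J + L → G (k = 0.00830 M⁻¹ s⁻¹)
    2 L → E (k = 0.00710 M⁻¹ s⁻¹)

**Neighbouring flask.** The flask parts from the forecast on the stop: at 5.00 h its D, the limiting reagent, stands at 0 % of the charge and L at 1.88 × 10⁻⁶ M, while J stands beside 0.304 M of E. The neighbour flask holds 1.7 M of Q, with D unchanged. The remainder slope carries J from theta to 37.9 % there, and G to 62.1 %. The neighbour flask gives J 39.4 % and G 60.6 %.

The readings were computed from invented constants; noise was put on by code.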